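**Retrosynthetic overview**
1. Ring A is bought as phloroglucinol (1) and ring B as 4-hydroxyphenylacetic acid (2). Ring C is the only ring made: Friedel–Crafts union to deoxybenzoin 3, then closure of the pyranone through the O1–C2 carbon–oxygen bond to genistein (4).
2. The 7-OH is masked as its MOM ether (5), so the 4'-OH is the only free, non-chelated phenol.
3. Each C-prenyl group is traced back to an aryl O–C(CH3)2CH=CH2 ether bond. Alcohol 6 is turned through alkoxide 7 into carbonate 8; palladium catalysis makes the carbon–oxygen bond and a [3,3] shift passes the prenyl unit to the ortho carbon, twice in one flask (9, 10, 11, then 12).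
4. MOM removal gives the target 13.

Assumption: the target has no stereocentre and no stereogenic double bond, so the given structure is its only stereoisomer and no stereocontrol is needed.

**Route**

Step 1
Reactants: 1 phloroglucinol (benzene-1,3,5-triol); 2 4-hydroxyphenylacetic acid
Product: 4 genistein (5,7-dihydroxy-3-(4-hydroxyphenyl)-4H-chromen-4-one), via deoxybenzoin 3 (not isolated)
Conditions: BF3·OEt2 (solvent), 85 °C, 1.5 h; then DMF, MsCl (3 equiv), 70 °C, 2 h; pour into water
Reagents that add atoms: N,N-dimethylformamide, CN(C)C=O (supplies C2)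
Why: BF3-promoted Friedel–Crafts acylation of the symmetric, very nucleophilic phloroglucinol gives deoxybenzoin 3, whose enol is C-formylated by the Vilsmeier-type iminium from DMF and MsCl, after which the ortho-OH closes ring C through the O1–C2 carbon–oxygen bond with loss of dimethylamine (the known one-pot deoxybenzoin isoflavone synthesis).

Step 2
Reactants: 4 genistein
Product: 5 genistein 7-O-methoxymethyl ether (5-hydroxy-3-(4-hydroxyphenyl)-7-(methoxymethoxy)-4H-chromen-4-one)
Conditions: MOMCl (1.05 equiv), K2CO3 (1.0 equiv), DMF, 0 °C to rt, 3 h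
Reagents that add atoms: chloromethyl methyl ether (MOMCl), COCCl
Why: The 7-OH, para to the pyranone carbonyl, is the most acidic phenol, so one equivalent of K2CO3 forms only the 7-phenoxide, which is O-alkylated by MOMCl (Williamson-type etherification) while the chelated 5-OH and the 4'-OH stay free.

Step 3
Reactants: 6 2-methylbut-3-en-2-ol
Product: 8 tert-butyl (2-methylbut-3-en-2-yl) carbonate, via lithium alkoxide 7 (not isolated)
Conditions: n-BuLi (1.05 equiv), THF, −78 to 0 °C; then Boc2O (1.1 equiv), 0 °C to rt; H2O work-up, distillation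
Reagents that add atoms: di-tert-butyl dicarbonate (Boc2O), CC(C)(C)OC(=O)OC(=O)OC(C)(C)C; n-butyllithium, [Li]CCCC (gives the lithium of 7 only)
Why: Acylation of the tertiary lithium alkoxide 7 by Boc2O gives the mixed allyl tert-butyl carbonate, the standard ionisable partner for Tsuji–Trost chemistry.

Step 4
Reactants: 5 genistein 7-O-methoxymethyl ether; 8 tert-butyl (2-methylbut-3-en-2-yl) carbonate (2.6 equiv in two charges)
Product: 12 MOM-protected diprenylgenistein (5-hydroxy-3-[4-hydroxy-3,5-bis(3-methylbut-2-en-1-yl)phenyl]-7-(methoxymethoxy)-4H-chromen-4-one), via first tert-prenyl ether 9 (not isolated), via monoprenyl phenol 10 (not isolated), via second tert-prenyl ether 11 (not isolated)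
Conditions: Pd(PPh3)4 (5 mol %), 8 (1.3 equiv), 1,4-dioxane, 25 °C, 1 h, then 100 °C, 5 h; cool to 25 °C, second charge of Pd(PPh3)4 (3 mol %) and 8 (1.3 equiv), 25 °C, 1 h, then 100 °C, 5 h
Reagents that add atoms: none
Why: Proposed new method: a one-flask, twofold decarboxylative O-(1,1-dimethylallyl)ation / aromatic Claisen relay under zerovalent palladium catalysis, in which Pd(PPh3)4 ionises 8 to a 1,1-dimethyl-π-allylpalladium cation and tert-butoxide (after loss of CO2), the alkoxide deprotonates the more acidic, open 4'-OH and not the chelated 5-OH, and the phenoxide attacks the more substituted allyl terminus to form the aryl C–O bond of 9; heating drives the chair [3,3] shift to the free ortho carbon and rearomatisation to 10, and the second charge repeats the sequence through 11 to 12; the palladium keeps branched and linear O-prenyl ethers in equilibrium by re-ionisation while only the branched ether rearranges at 100 °C, so material is funnelled irreversibly to C-prenyl, and the relay stops at 12 because the para position is blocked and both ortho positions are then filled; the closest known chemistry is the Tsuji–Trost O-tert-prenylation of phenols with tertiary allyl carbonates and the separate thermal Claisen rearrangement of isolated aryl 1,1-dimethylallyl ethers, which have not been merged and iterated in one flask to place two ortho prenyl groups on an isoflavone.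

Step 5
Reactants: 12 MOM-protected diprenylgenistein
Product: 13 3',5'-diprenylgenistein (5,7-dihydroxy-3-[4-hydroxy-3,5-bis(3-methylbut-2-en-1-yl)phenyl]-4H-chromen-4-one)
Conditions: HCl (1 M in MeOH/H2O 9:1), 40 °C, 3 h
Reagents that add atoms: none
Why: Acid-catalysed acetal hydrolysis cleaves the MOM ether of the most acidic (7-) phenol through the methoxymethyl oxocarbenium ion under dilute HCl, conditions mild enough that protonation of the trisubstituted prenyl olefins (chroman formation) is slow.

**Compound list**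
1 | phloroglucinol (benzene-1,3,5-triol) | Oc1cc(O)cc(O)c1 | starting material
2 | 4-hydroxyphenylacetic acid | OC(=O)Cc1ccc(O)cc1 | starting material
3 | 2-(4-hydroxyphenyl)-1-(2,4,6-trihydroxyphenyl)ethan-1-one (deoxybenzoin) | O=C(Cc1ccc(O)cc1)c1c(O)cc(O)cc1O | intermediate (not isolated)
4 | genistein, 5,7-dihydroxy-3-(4-hydroxyphenyl)-4H-chromen-4-one | O=c1c(-c2ccc(O)cc2)coc2cc(O)cc(O)c12 | intermediate
5 | 5-hydroxy-3-(4-hydroxyphenyl)-7-(methoxymethoxy)-4H-chromen-4-one | COCOc1cc(O)c2c(c1)occ(-c1ccc(O)cc1)c2=O | intermediate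
6 | 2-methylbut-3-en-2-ol | CC(C)(O)C=C | starting material
7 | lithium 2-methylbut-3-en-2-olate | [Li+].[O-]C(C)(C)C=C | intermediate (not isolated)
8 | tert-butyl (2-methylbut-3-en-2-yl) carbonate | C=CC(C)(C)OC(=O)OC(C)(C)C | intermediate
9 | 5-hydroxy-7-(methoxymethoxy)-3-[4-(2-methylbut-3-en-2-yloxy)phenyl]-4H-chromen-4-one | COCOc1cc(O)c2c(c1)occ(-c1ccc(OC(C)(C)C=C)cc1)c2=O | intermediate (not isolated)
10 | 5-hydroxy-3-[4-hydroxy-3-(3-methylbut-2-en-1-yl)phenyl]-7-(methoxymethoxy)-4H-chromen-4-one | COCOc1cc(O)c2c(c1)occ(-c1ccc(O)c(CC=C(C)C)c1)c2=O | intermediate (not isolated)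
11 | 5-hydroxy-7-(methoxymethoxy)-3-[3-(3-methylbut-2-en-1-yl)-4-(2-methylbut-3-en-2-yloxy)phenyl]-4H-chromen-4-one | COCOc1cc(O)c2c(c1)occ(-c1ccc(OC(C)(C)C=C)c(CC=C(C)C)c1)c2=O | intermediate (not isolated)
12 | 5-hydroxy-3-[4-hydroxy-3,5-bis(3-methylbut-2-en-1-yl)phenyl]-7-(methoxymethoxy)-4H-chromen-4-one | COCOc1cc(O)c2c(c1)occ(-c1cc(CC=C(C)C)c(O)c(CC=C(C)C)c1)c2=O | intermediate
13 | 3',5'-diprenylgenistein, 5,7-dihydroxy-3-[4-hydroxy-3,5-bis(3-methylbut-2-en-1-yl)phenyl]-4H-chromen-4-one | CC(C)=CCc1cc(-c2coc3cc(O)cc(O)c3c2=O)cc(CC=C(C)C)c1O | target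

**Step count**
Total steps: 5. Longest linear sequence: 4 (steps 1, 2, 4, 5); step 3 is a one-step side branch.

**Three steps most likely to fail**

Step 4 (the new relay). The risks are a stalled second etherification on the now ortho-substituted phenol 10, loss of the allyl unit as isoprene at 100 °C, and some alkylation at the 5-OH once the 4'-position is hindered. The fallback uses only known reactions, sets out from 5 and comes back at 12. Compound 5 is O-allylated (allyl bromide, K2CO3, acetone, reflux) to the 4'-O-allyl ether F1. Thermal Claisen rearrangement (N,N-diethylaniline, 200 °C) gives the 3'-allyl phenol F2. A second O-allylation gives the allyl ether F3, and a second Claisen rearrangement gives the 3',5'-diallyl phenol F4. Olefin cross-metathesis of F4 with excess 2-methylbut-2-ene (second-generation Grubbs catalyst, (H2IMes)(PCy3)Cl2Ru=CHPh, 5 mol %, CH2Cl2, 40 °C) converts both allyl groups into prenyl groups and delivers 12.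

Step 2 (mono-protection). The risk is a mixture of 7-O-MOM, 4',7-bis-MOM and unreacted 4. The fallback sets out from 4 and comes back at 5. Peracetylation (Ac2O, pyridine) gives genistein 4',5,7-triacetate F5. The most labile 7-acetate is removed selectively with thiophenol and imidazole in N-methylpyrrolidone at 0 °C to give 4',5-di-O-acetylgenistein F6. The single free 7-OH is protected (MOMCl, i-Pr2NEt, CH2Cl2) to give 4',5-di-O-acetyl-7-O-(methoxymethyl)genistein F7. Methanolysis of the two acetates (K2CO3, MeOH, rt) gives 5.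

Step 5 (acidic deprotection next to two ortho-prenyl phenol units). The risk is acid-induced cyclisation of a prenyl group onto the 4'-OH to a 2,2-dimethylchroman. The fallback replaces the acid-labile group by a fluoride-labile one, sets out from 4 and comes back at 13. Compound 4 is alkylated at the 7-OH with 2-(trimethylsilyl)ethoxymethyl chloride (K2CO3, 1.0 equiv, DMF, 0 °C) to give 7-O-SEM-genistein F8. F8 is carried through the step 4 relay with carbonate 8, via the first tert-prenyl ether F9, the monoprenyl phenol F10 and the second tert-prenyl ether F11, to 7-O-SEM-3',5'-diprenylgenistein F12. Tetrabutylammonium fluoride (3 equiv, THF, 50 °C) then removes the SEM group without acid and gives 13.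

**Further compounds**
F1 | step 4 | 5-hydroxy-7-(methoxymethoxy)-3-[4-(prop-2-en-1-yloxy)phenyl]-4H-chromen-4-one | COCOc1cc(O)c2c(c1)occ(-c1ccc(OCC=C)cc1)c2=O
F2 | step 4 | 5-hydroxy-3-[4-hydroxy-3-(prop-2-en-1-yl)phenyl]-7-(methoxymethoxy)-4H-chromen-4-one | COCOc1cc(O)c2c(c1)occ(-c1ccc(O)c(CC=C)c1)c2=O
F3 | step 4 | 5-hydroxy-7-(methoxymethoxy)-3-[3-(prop-2-en-1-yl)-4-(prop-2-en-1-yloxy)phenyl]-4H-chromen-4-one | COCOc1cc(O)c2c(c1)occ(-c1ccc(OCC=C)c(CC=C)c1)c2=O
F4 | step 4 | 5-hydroxy-3-[4-hydroxy-3,5-di(prop-2-en-1-yl)phenyl]-7-(methoxymethoxy)-4H-chromen-4-one | COCOc1cc(O)c2c(c1)occ(-c1cc(CC=C)c(O)c(CC=C)c1)c2=O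
F5 | step 2 | genistein 4',5,7-triacetate | CC(=O)Oc1ccc(cc1)-c1coc2cc(OC(C)=O)cc(OC(C)=O)c2c1=O
F6 | step 2 | 4',5-di-O-acetylgenistein | CC(=O)Oc1ccc(cc1)-c1coc2cc(O)cc(OC(C)=O)c2c1=O
F7 | step 2 | 4',5-di-O-acetyl-7-O-(methoxymethyl)genistein | COCOc1cc(OC(C)=O)c2c(c1)occ(-c1ccc(OC(C)=O)cc1)c2=O
F8 | step 5 | 5-hydroxy-3-(4-hydroxyphenyl)-7-{[2-(trimethylsilyl)ethoxy]methoxy}-4H-chromen-4-one | C[Si](C)(C)CCOCOc1cc(O)c2c(c1)occ(-c1ccc(O)cc1)c2=O
F9 | step 5 | 5-hydroxy-3-[4-(2-methylbut-3-en-2-yloxy)phenyl]-7-{[2-(trimethylsilyl)ethoxy]methoxy}-4H-chromen-4-one | C[Si](C)(C)CCOCOc1cc(O)c2c(c1)occ(-c1ccc(OC(C)(C)C=C)cc1)c2=O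
F10 | step 5 | 5-hydroxy-3-[4-hydroxy-3-(3-methylbut-2-en-1-yl)phenyl]-7-{[2-(trimethylsilyl)ethoxy]methoxy}-4H-chromen-4-one | C[Si](C)(C)CCOCOc1cc(O)c2c(c1)occ(-c1ccc(O)c(CC=C(C)C)c1)c2=O
F11 | step 5 | 5-hydroxy-3-[3-(3-methylbut-2-en-1-yl)-4-(2-methylbut-3-en-2-yloxy)phenyl]-7-{[2-(trimethylsilyl)ethoxy]methoxy}-4H-chromen-4-one | C[Si](C)(C)CCOCOc1cc(O)c2c(c1)occ(-c1ccc(OC(C)(C)C=C)c(CC=C(C)C)c1)c2=O
F12 | step 5 | 5-hydroxy-3-[4-hydroxy-3,5-bis(3-methylbut-2-en-1-yl)phenyl]-7-{[2-(trimethylsilyl)ethoxy]methoxy}-4H-chromen-4-one | C[Si](C)(C)CCOCOc1cc(O)c2c(c1)occ(-c1cc(CC=C(C)C)c(O)c(CC=C(C)C)c1)c2=O
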